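**Retrosynthetic overview**

1. Locants: ring A is the 4-hydroxyphenyl ring (C1 carries the stilbene vinyl, C3 the geranyl group, C4 the OH), ring B is the resorcinol ring, and the geranyl chain is C1'–C8'. The last step removes three silyl ethers from 13.
2. Key disconnection: the C1'–C2' bond (benzylic CH2 to vinylic CH), giving benzylic chloride 9 and the C8 enyne 11. One flask adds methyl and aluminium syn across the alkyne and cross-couples the resulting alkenylalane with 9. This creates the C3' methyl, the (E)-C2'=C3' olefin and the fragment-joining bond together.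
3. Enabling feature: C1' is both benzylic to ring A C3 and allylic to the trisubstituted C2'=C3' bond, on which the C3' methyl is cis to C1'. That cis Me/CH2Ar pair is the imprint of a syn methyl–metal addition to a terminal alkyne. With C2' as an sp2 nucleophile, allylic transposition, O-alkylation and attack on the more nucleophilic ring B are excluded.
4. Stilbene C=C: Heck reaction of ring A bromide 5 with ring B styrene 3, then CHO → CH2OH → CH2Cl.
5. No ring is formed in the route: rings A and B come from 5-bromosalicylaldehyde and 3,5-dihydroxybenzaldehyde.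

Key step: step 8

Remark: all silyl ethers are tert-butyldimethylsilyl (TBS); 5-bromo-2-methylpent-2-ene and the lithium acetylide–ethylenediamine complex are taken as commercial.

**Route**

Step 1
Reactants: 1 3,5-dihydroxybenzaldehyde
Product: 2 3,5-bis(tert-butyldimethylsilyloxy)benzaldehyde
Conditions: TBSCl (2.4 equiv), imidazole (5 equiv), DMF, 0 °C → rt
Reagents that add atoms: tert-butyldimethylsilyl chloride CC(C)(C)[Si](C)(C)Cl
Why: Imidazole-promoted silyl ether formation should mask both phenols, which would otherwise quench the ylide, the Heck base and the alane used later.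

Step 2
Reactants: 2 3,5-bis(tert-butyldimethylsilyloxy)benzaldehyde
Product: 3 3,5-bis(tert-butyldimethylsilyloxy)styrene
Conditions: Ph3PCH3Br, n-BuLi, THF, 0 °C; then 2, 0 °C → rt
Reagents that add atoms: methyltriphenylphosphonium bromide C[P+](c1ccccc1)(c1ccccc1)c1ccccc1.[Br-]
Why: Wittig methylenation of the aryl aldehyde with the non-stabilised ylide should give the terminal styrene, and aryl silyl ethers tolerate the preformed ylide.

Step 3
Reactants: 4 5-bromo-2-hydroxybenzaldehyde
Product: 5 5-bromo-2-(tert-butyldimethylsilyloxy)benzaldehyde
Conditions: TBSCl (1.2 equiv), imidazole (2.5 equiv), DMF, rt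
Reagents that add atoms: tert-butyldimethylsilyl chloride CC(C)(C)[Si](C)(C)Cl
Why: Imidazole-promoted silylation of the phenol should proceed cleanly and leaves aldehyde and aryl bromide untouched.

Step 4
Reactants: 5 5-bromo-2-(tert-butyldimethylsilyloxy)benzaldehyde; 3 3,5-bis(tert-butyldimethylsilyloxy)styrene
Product: 6 5-[(E)-2-[3,5-bis(tert-butyldimethylsilyloxy)phenyl]ethenyl]-2-(tert-butyldimethylsilyloxy)benzaldehyde
Conditions: Pd2(dba)3 (1.5 mol%), [HP(t-Bu)3]BF4 (6 mol%), Cy2NMe (1.2 equiv), 1,4-dioxane, rt → 50 °C
Reagents that add atoms: none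
Why: In this Mizoroki–Heck reaction, oxidative addition of the unhindered aryl bromide, β-selective syn insertion of the styrene and syn β-hydride elimination should give the (E)-stilbene; the bulky electron-rich phosphine allows near-ambient temperature, so silyl ethers and aldehyde should survive.

Step 5
Reactants: 6 5-[(E)-2-[3,5-bis(tert-butyldimethylsilyloxy)phenyl]ethenyl]-2-(tert-butyldimethylsilyloxy)benzaldehyde
Product: 7 {5-[(E)-2-[3,5-bis(tert-butyldimethylsilyloxy)phenyl]ethenyl]-2-(tert-butyldimethylsilyloxy)phenyl}methanol
Conditions: NaBH4, THF/MeOH, 0 °C; aq. NH4Cl quench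
Reagents that add atoms: none
Why: Borohydride reduction is chemoselective for the aldehyde; the stilbene and the aryl silyl ethers should not react at 0 °C, and a prompt quench limits silyl migration to the new alkoxide.

Step 6
Reactants: 7 {5-[(E)-2-[3,5-bis(tert-butyldimethylsilyloxy)phenyl]ethenyl]-2-(tert-butyldimethylsilyloxy)phenyl}methanol
Product: 9 tert-butyl{2-(chloromethyl)-4-[(E)-2-[3,5-bis(tert-butyldimethylsilyloxy)phenyl]ethenyl]phenoxy}dimethylsilane, via benzylic mesylate 8 (not isolated)
Conditions: MsCl, Et3N, THF, 0 °C; then LiCl, 0 °C → rt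
Reagents that add atoms: lithium chloride [Li+].[Cl-] (chlorine of 9); methanesulfonyl chloride CS(=O)(=O)Cl (mesyl group of 8 only)
Why: Mesylation followed by SN2 displacement with chloride at the primary benzylic carbon should give the chloride under non-acidic conditions that preserve the aryl silyl ethers.

Step 7
Reactants: 10 5-bromo-2-methylpent-2-ene
Product: 11 6-methylhept-5-en-1-yne
Conditions: LiC≡CH·H2NCH2CH2NH2 (1.3 equiv), DMSO, 10 °C → rt
Reagents that add atoms: lithium acetylide (as its ethylenediamine complex) [Li+].[C-]#C
Why: SN2 alkylation of lithium acetylide by the primary bromide in DMSO should outrun E2 elimination and deliver the terminal enyne.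

Step 8
Reactants: 11 6-methylhept-5-en-1-yne; 9 tert-butyl{2-(chloromethyl)-4-[(E)-2-[3,5-bis(tert-butyldimethylsilyloxy)phenyl]ethenyl]phenoxy}dimethylsilane
Product: 13 tris(tert-butyldimethylsilyl) ether of schweinfurthin I, via alkenylalane 12 (not isolated)
Conditions: 11 (1.5 equiv), AlMe3 (3 equiv), Cp2ZrCl2 (0.25 equiv), ClCH2CH2Cl, 0 °C → rt; volatiles removed in vacuo; then 9 (1 equiv), Pd(PPh3)4 (5 mol%), THF, rt
Reagents that add atoms: trimethylaluminium C[Al](C)C (the C3' methyl; the AlMe2 group of 12)
Why: Cp2ZrCl2-assisted syn methylmetalation of the terminal alkyne of 11 should place methyl on the internal carbon and aluminium on the terminal carbon, giving (E)-alkenylalane 12 with methyl and metal cis; zerovalent palladium then inserts into the benzylic C–Cl bond of 9, the alkenyl group transfers from aluminium to palladium with retention, and reductive elimination forms the C1'–C2' bond. The closest known reaction type is the Negishi zirconium-catalysed carboalumination of terminal alkynes followed by palladium-catalysed alkenyl–benzyl cross-coupling of the alkenylalane with a benzylic halide, the established route to allylated arenes. No ring is closed and no stereocentre is created; the only stereochemical element, the (E)-C2'=C3' double bond, is fixed by the syn addition and should pass through transmetalation and reductive elimination without isomerisation. The step needs regioselective carbometalation (the unhindered CH terminus of the alkyne takes the metal, and the trisubstituted C6'=C7' olefin does not react), alkenyl-over-methyl transfer from aluminium (the sp2 carbon transmetalates faster) and reaction only at the benzylic chloride (aryl silyl ethers and the stilbene are inert to zerovalent palladium and to the alane at room temperature). Because C2' arrives as the nucleophile and C1' is already fixed to ring A C3, allylic transposition, O-alkylation and alkylation of the more electron-rich ring B cannot occur, and the absence of Brønsted acid avoids cyclisation of the geranyl chain onto the oxygen.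

Step 9
Reactants: 13 tris(tert-butyldimethylsilyl) ether of schweinfurthin I
Product: 14 schweinfurthin I
Conditions: TBAF (3.6 equiv), AcOH (3.6 equiv), THF, 0 °C → rt, argon, exclusion of light
Reagents that add atoms: none
Why: Fluoride-induced cleavage of the three aryl silyl ethers should be fast; the acetic acid buffer keeps the polyphenol protonated (limiting base-promoted oxidation) yet is too weak to cyclise the ortho-geranyl phenol to a chroman.

**Compound list**

1 | 3,5-dihydroxybenzaldehyde | O=Cc1cc(O)cc(O)c1 | starting material
2 | 3,5-bis(tert-butyldimethylsilyloxy)benzaldehyde | O=Cc1cc(O[Si](C)(C)C(C)(C)C)cc(O[Si](C)(C)C(C)(C)C)c1 | intermediate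
3 | 3,5-bis(tert-butyldimethylsilyloxy)styrene | C=Cc1cc(O[Si](C)(C)C(C)(C)C)cc(O[Si](C)(C)C(C)(C)C)c1 | intermediate
4 | 5-bromo-2-hydroxybenzaldehyde (5-bromosalicylaldehyde) | O=Cc1cc(Br)ccc1O | starting material
5 | 5-bromo-2-(tert-butyldimethylsilyloxy)benzaldehyde | O=Cc1cc(Br)ccc1O[Si](C)(C)C(C)(C)C | intermediate
6 | 5-[(E)-2-[3,5-bis(tert-butyldimethylsilyloxy)phenyl]ethenyl]-2-(tert-butyldimethylsilyloxy)benzaldehyde | O=Cc1cc(/C=C/c2cc(O[Si](C)(C)C(C)(C)C)cc(O[Si](C)(C)C(C)(C)C)c2)ccc1O[Si](C)(C)C(C)(C)C | intermediate
7 | {5-[(E)-2-[3,5-bis(tert-butyldimethylsilyloxy)phenyl]ethenyl]-2-(tert-butyldimethylsilyloxy)phenyl}methanol | OCc1cc(/C=C/c2cc(O[Si](C)(C)C(C)(C)C)cc(O[Si](C)(C)C(C)(C)C)c2)ccc1O[Si](C)(C)C(C)(C)C | intermediate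
8 | benzylic methanesulfonate of 7 (not isolated) | CS(=O)(=O)OCc1cc(/C=C/c2cc(O[Si](C)(C)C(C)(C)C)cc(O[Si](C)(C)C(C)(C)C)c2)ccc1O[Si](C)(C)C(C)(C)C | intermediate
9 | tert-butyl{2-(chloromethyl)-4-[(E)-2-[3,5-bis(tert-butyldimethylsilyloxy)phenyl]ethenyl]phenoxy}dimethylsilane | ClCc1cc(/C=C/c2cc(O[Si](C)(C)C(C)(C)C)cc(O[Si](C)(C)C(C)(C)C)c2)ccc1O[Si](C)(C)C(C)(C)C | intermediate
10 | 5-bromo-2-methylpent-2-ene | CC(C)=CCCBr | starting material
11 | 6-methylhept-5-en-1-yne | C#CCCC=C(C)C | intermediate
12 | [(E)-2,6-dimethylhepta-1,5-dien-1-yl]dimethylalane (not isolated) | CC(C)=CCC/C(C)=C/[Al](C)C | intermediate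
13 | tris(tert-butyldimethylsilyl) ether of schweinfurthin I | CC(C)=CCC/C(C)=C/Cc1cc(/C=C/c2cc(O[Si](C)(C)C(C)(C)C)cc(O[Si](C)(C)C(C)(C)C)c2)ccc1O[Si](C)(C)C(C)(C)C | intermediate
14 | schweinfurthin I | CC(C)=CCC/C(C)=C/Cc1cc(/C=C/c2cc(O)cc(O)c2)ccc1O | target

**Step count and risks**

Total step count: 9. Longest linear sequence: 7 steps (steps 1, 2, 4, 5, 6, 8, 9).

Steps most likely to fail:

Step 8. What may go wrong: protonolysis of the alkenylalane by adventitious moisture, competing methyl transfer from aluminium to the benzylic palladium species, or reductive homocoupling of the benzylic chloride. The fallback sets out from 11 and 9 and comes back at 13, with the polarity of the union reversed. The carboalumination of 11 (AlMe3, Cp2ZrCl2) is quenched with iodine to give isolable (E)-1-iodo-2,6-dimethylhepta-1,5-diene F1. Chloride 9 is converted with zinc dust and LiCl in THF into the benzylic zinc chloride F2. A Negishi coupling of F2 with F1 (Pd(PPh3)4, THF, rt) should then give 13; the metal now carries no methyl ligands and the alkenyl partner is a purified, geometrically defined iodide.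

Step 4. What may go wrong: loss of the formyl-activated ring A silyl ether under the amine base, or arylation at the internal styrene carbon leading to a 1,1-diarylethene. The fallback sets out from 3 and comes back at 6. Cross-metathesis of 3 with vinylboronic acid pinacol ester (second-generation Grubbs catalyst, CH2Cl2, 40 °C) should give the (E)-alkenylboronic ester F3. Suzuki–Miyaura coupling of F3 with bromide 5 (PdCl2(dppf), K3PO4, THF/H2O, 40 °C) should then give 6 with the olefin geometry fixed before the C–C coupling.

Step 9. What may go wrong: air oxidation of the electron-rich phenoxides formed during fluoride treatment, light-induced E-to-Z isomerisation of the stilbene, or incomplete cleavage giving mixtures of partly silylated phenols. The fallback sets out from 13 and comes back at 14. Fluoride cleavage is run in the presence of acetic anhydride (TBAF, Ac2O, THF, 0 °C), so that each phenoxide is acetylated as it forms, giving the air-stable schweinfurthin I triacetate F4, which can be purified. Mild transesterification (catalytic K2CO3, degassed MeOH, 0 °C) should then release 14.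

**Further compounds**

F1 | step 8 | (E)-1-iodo-2,6-dimethylhepta-1,5-diene | CC(C)=CCC/C(C)=C/I
F2 | step 8 | {5-[(E)-2-[3,5-bis(tert-butyldimethylsilyloxy)phenyl]ethenyl]-2-(tert-butyldimethylsilyloxy)benzyl}zinc chloride | Cl[Zn]Cc1cc(/C=C/c2cc(O[Si](C)(C)C(C)(C)C)cc(O[Si](C)(C)C(C)(C)C)c2)ccc1O[Si](C)(C)C(C)(C)C
F3 | step 4 | 2-[(E)-2-[3,5-bis(tert-butyldimethylsilyloxy)phenyl]ethenyl]-4,4,5,5-tetramethyl-1,3,2-dioxaborolane | CC1(C)OB(/C=C/c2cc(O[Si](C)(C)C(C)(C)C)cc(O[Si](C)(C)C(C)(C)C)c2)OC1(C)C
F4 | step 9 | schweinfurthin I triacetate | CC(C)=CCC/C(C)=C/Cc1cc(/C=C/c2cc(OC(C)=O)cc(OC(C)=O)c2)ccc1OC(C)=O
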